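**Strategy.** The cyclopentane end group is traced back to a six-membered ring from (R)-carvone. In the target, C7 is an exocyclic carbon on C6, directly beside the quaternary carbinol carbon C5 of the ring C2–C3–C4–C5–C6; a Wolff ring contraction creates exactly this arrangement. In one photochemical operation the C5–C6 bond forms, the five-membered ring appears and C7 leaves the ring as a methyl ester. The precursor is a 2-diazocyclohexanone whose carbonyl carbon (future C7) lies between the diazo carbon (future C6) and a silyl-protected tertiary carbinol carbon (future C5), with the isopropenyl-bearing C2 on the other flank. The polyene is then attached by Horner–Wadsworth–Emmons and Wittig olefinations.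

Key step: step 6

Remark: atom labels C1–C20 follow carotenoid numbering of the target, which is (2R,5R,6S) and all-E.
Remark: the secondary carbinol centre of 4 and 5 is expected as an epimer mixture that step 3 erases, so its descriptor is left open.
Assumption: (3E,5E)-pseudoionone is taken as purchasable single isomer; technical material would first be freed of its 5Z isomer.

Step 1
Reactants: 1 (R)-carvone; 2 hydrogen peroxide
Product: 3 (1R,4R,6R)-1-methyl-4-(prop-1-en-2-yl)-7-oxabicyclo[4.1.0]heptan-2-one
Conditions: 30% H2O2, NaOH (cat.), MeOH, 0 °C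
Reagents that add atoms: hydrogen peroxide, OO
Why: Weitz–Scheffer nucleophilic epoxidation touches only the enone, and axial attack of hydroperoxide on the conformer with an equatorial isopropenyl group should place the epoxide oxygen on the face opposite to that group, which fixes the future C5 configuration.

Step 2
Reactants: 3
Product: 5 (1R,4R)-1-methyl-4-(prop-1-en-2-yl)cyclohexane-1,2-diol (C2 epimers), via epoxy alkoxide 4 (not isolated)
Conditions: LiAlH4, THF, 0 °C to reflux; H2O
Reagents that add atoms: none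
Why: Hydride reduction of the ketone is followed by SN2 opening of the epoxide at its secondary carbon (the other terminus is tertiary and deactivated by the neighbouring alkoxide), so the tertiary C–O bond is never broken and the tertiary carbinol keeps the epoxide configuration.

Step 3
Reactants: 5
Product: 6 (2R,5R)-2-hydroxy-2-methyl-5-(prop-1-en-2-yl)cyclohexan-1-one
Conditions: IBX, DMSO, rt
Reagents that add atoms: none
Why: IBX oxidation of a secondary/tertiary 1,2-diol should stop at the α-ketol without glycol cleavage, and it merges both carbinol epimers while leaving the tertiary alcohol and the alkene alone.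

Step 4
Reactants: 6; 7 triethylsilyl trifluoromethanesulfonate
Product: 8 (2R,5R)-2-methyl-5-(prop-1-en-2-yl)-2-(triethylsilyloxy)cyclohexan-1-one
Conditions: TESOTf, 2,6-lutidine, CH2Cl2, −78 to 0 °C
Reagents that add atoms: triethylsilyl trifluoromethanesulfonate, CC[Si](CC)(CC)OS(=O)(=O)C(F)(F)F
Why: Silyl triflate silylation caps the hindered tertiary alcohol, which blocks α-ketol rearrangement under the coming base and later retro-aldol cleavage, and the group is chosen to fall off in the acidic methanol of step 12.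

Step 5
Reactants: 8; 9 2,2,2-trifluoroethyl trifluoroacetate; 10 4-acetamidobenzenesulfonyl azide
Product: 12 (3S,6R)-2-diazo-6-methyl-3-(prop-1-en-2-yl)-6-(triethylsilyloxy)cyclohexan-1-one, via trifluoroacetyl ketone 11 (not isolated)
Conditions: LiN(SiMe3)2, THF, −78 °C; CF3CO2CH2CF3; aq. HCl work-up; crude 11, p-ABSA, Et3N, H2O, MeCN, rt
Reagents that add atoms: 4-acetamidobenzenesulfonyl azide, CC(=O)Nc1ccc(cc1)S(=O)(=O)N=[N+]=[N-]
Why: Claisen-type trifluoroacetylation followed by detrifluoroacetylative (Regitz-type) diazo transfer is regiospecific because the ketone can enolise only toward its single α-methylene group, the other α-carbon being quaternary, and no stereocentre is touched.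

Step 6
Reactants: 12; 13 methanol
Product: 16 methyl (1S,2R,5R)-2-methyl-5-(prop-1-en-2-yl)-2-(triethylsilyloxy)cyclopentane-1-carboxylate, via ketene 14 (not isolated), via cis ester 15 (not isolated)
Conditions: hν (medium-pressure Hg lamp, Pyrex), MeOH, 0 °C; then NaOMe (cat.), 0 °C to rt, short
Reagents that add atoms: methanol, CO
Why: Light expels N2 from the diazo ketone, whose ring holds the diazo and carbonyl groups syn, and the quaternary carbon C5 shifts from the carbonyl carbon C7 to the diazo carbon C6 as nitrogen leaves, giving ketene 14, which methanol captures as the ester. The closest known reaction type is the photochemical Wolff ring contraction of 2-diazocycloalkanones to cycloalkanecarboxylates. The ring C2–C3–C4–C5–C6 is closed by this 1,2-shift of a ring bond (contraction of the six-membered ring), not by a cyclisation, so no other ring size can arise. C5 migrates with retention and C2 is a spectator; the new stereocentre C6 is fixed by thermodynamic control, since methoxide should equilibrate any cis ester 15 to the epimer whose ester is trans to both the isopropenyl group on C2 and the methyl group on C5. The step needs rearrangement to outrun 1,2-hydrogen shift and O–H insertion, which direct photolysis of a syn-locked cyclic diazo ketone favours, and it needs no regiocontrol because C5 is the only group on C7 that can migrate.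

Step 7
Reactants: 16; 17 dioxygen
Product: 18 methyl (1S,2R,5R)-5-(2-hydroxypropan-2-yl)-2-methyl-2-(triethylsilyloxy)cyclopentane-1-carboxylate
Conditions: Co(acac)2 (cat.), PhSiH3, O2 (1 atm), THF, rt
Reagents that add atoms: dioxygen, O=O
Why: Mukaiyama hydration delivers a hydrogen atom to the terminal carbon of the only alkene and traps the tertiary radical with O2, giving the Markovnikov C1 alcohol without a new stereocentre, and the trans ester cannot lactonise onto it.

Step 8
Reactants: 18
Product: 19 [(1R,2R,5R)-5-(2-hydroxypropan-2-yl)-2-methyl-2-(triethylsilyloxy)cyclopentyl]methanol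
Conditions: i-Bu2AlH (excess), CH2Cl2, −78 °C to rt; aq. KNaC4H4O6
Reagents that add atoms: none
Why: Hydride reduction of the ester to the primary alcohol should leave the tertiary silyl ether and all three stereocentres untouched.

Step 9
Reactants: 19
Product: 20 (1S,2R,5R)-5-(2-hydroxypropan-2-yl)-2-methyl-2-(triethylsilyloxy)cyclopentane-1-carbaldehyde
Conditions: Dess–Martin periodinane, NaHCO3, CH2Cl2, 0 °C to rt; used at once
Reagents that add atoms: none
Why: Buffered Dess–Martin oxidation converts only the primary alcohol, and the trans-placed C1 hydroxyl cannot close to a lactol without a strained trans-fused bicycle, so the aldehyde should stay open and keep its C6 configuration.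

Step 10
Reactants: 20; 21 ethyl (2E)-4-(diethoxyphosphoryl)-3-methylbut-2-enoate
Product: 22 ethyl (2E,4E)-5-[(1S,2R,5R)-5-(2-hydroxypropan-2-yl)-2-methyl-2-(triethylsilyloxy)cyclopentyl]-3-methylpenta-2,4-dienoate
Conditions: 21 (excess), LiN(SiMe3)2, THF, −78 to 0 °C
Reagents that add atoms: ethyl (2E)-4-(diethoxyphosphoryl)-3-methylbut-2-enoate, CCOC(=O)/C=C(C)/CP(=O)(OCC)OCC
Why: The vinylogous Horner–Wadsworth–Emmons reaction adds C8–C11 with an E C7=C8 bond, the weakly basic phosphonate anion should add faster than it enolises the aldehyde, and any minor 9Z ester converges at the cation stage of step 12.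

Step 11
Reactants: 22
Product: 23 (2E,4E)-5-[(1S,2R,5R)-5-(2-hydroxypropan-2-yl)-2-methyl-2-(triethylsilyloxy)cyclopentyl]-3-methylpenta-2,4-dien-1-ol
Conditions: i-Bu2AlH (excess), CH2Cl2, −78 °C; aq. KNaC4H4O6
Reagents that add atoms: none
Why: 1,2-Reduction of the dienoate by the aluminium hydride gives the primary dienylic alcohol without touching the diene geometry.

Step 12
Reactants: 23; 24 triphenylphosphine hydrobromide
Product: 25 [(2E,4E)-5-[(1S,2R,5R)-2-hydroxy-5-(2-hydroxypropan-2-yl)-2-methylcyclopentyl]-3-methylpenta-2,4-dien-1-yl]triphenylphosphonium bromide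
Conditions: PPh3·HBr (slight excess), MeOH, 0 °C to rt
Reagents that add atoms: triphenylphosphine hydrobromide, [Br-].c1ccccc1[PH+](c1ccccc1)c1ccccc1
Why: SN1-type phosphonium salt formation, as used for carotenoid C15 building blocks, ionises the dienylic alcohol to a pentadienyl cation that triphenylphosphine captures at the unhindered terminus C11 as the E,E-diene, while the acidic methanol solvolyses the triethylsilyl ether in the same flask in no fixed order, the trans ring substitution keeping the C1 hydroxyl from closing onto the cation.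

Step 13
Reactants: 26 (3E,5E)-6,10-dimethylundeca-3,5,9-trien-2-one (pseudoionone); 27 vinylmagnesium bromide
Product: 28 (4E,6E)-3,7,11-trimethyldodeca-1,4,6,10-tetraen-3-ol (racemic)
Conditions: CH2=CHMgBr, THF, −20 to 0 °C; H2O
Reagents that add atoms: vinylmagnesium bromide, C=C[Mg]Br
Why: Grignard 1,2-addition to the dienone gives the tertiary divinyl carbinol, whose stereocentre is destroyed in the next step.

Step 14
Reactants: 28; 24 triphenylphosphine hydrobromide
Product: 29 [(2E,4E,6E)-3,7,11-trimethyldodeca-2,4,6,10-tetraen-1-yl]triphenylphosphonium bromide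
Conditions: PPh3·HBr, MeOH, 0 °C to rt; crystallisation
Reagents that add atoms: triphenylphosphine hydrobromide, [Br-].c1ccccc1[PH+](c1ccccc1)c1ccccc1
Why: Ionisation of the tertiary allylic alcohol and phosphine capture at the primary terminus (SN1 with allylic transposition) gives the conjugated triene salt with the thermodynamic E geometry at the new trisubstituted bond, the buffered acid leaving the isolated alkene alone.

Step 15
Reactants: 29; 30 (2E,4E,6E)-2,7-dimethylocta-2,4,6-trienedial
Product: 32 (2E,4E,6E,8E,10E,12E,14E)-2,7,11,15,19-pentamethylicosa-2,4,6,8,10,12,14,18-octaenal, via 8Z aldehyde 31 (not isolated)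
Conditions: NaOMe, CH2Cl2/MeOH, 0 °C to rt, 30 in excess, dark; then reflux in EtOAc
Reagents that add atoms: (2E,4E,6E)-2,7-dimethylocta-2,4,6-trienedial, O=C/C(C)=C/C=C/C=C(C)/C=O
Why: Wittig mono-olefination of the symmetric dialdehyde (kept in excess to suppress double reaction) gives the C25 aldehyde, and the sterically hindered Z isomer at the new disubstituted bond should relax to E on gentle heating.

Step 16
Reactants: 25; 32
Product: 34 (2R,5R,6S)-2,6-cyclolycopene-1,5-diol (all-E; CNP0169920.4), via 11Z isomer 33 (not isolated)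
Conditions: NaOMe, CH2Cl2/MeOH, 0 °C to rt, dark, N2; then reflux in EtOAc, dark; crystallisation
Reagents that add atoms: aldehyde 32, CC(C)=CCC/C(C)=C/C=C/C(C)=C/C=C/C(C)=C/C=C/C=C(C)/C=O
Why: Wittig coupling of the hydroxylated C15 ylide with the C25 aldehyde forms C11=C12 under conditions that tolerate free tertiary alcohols, and the hindered 11Z isomer should equilibrate thermally to the all-E polyene without affecting C2, C5 or C6.

**Compound list**

1 | (R)-carvone | CC1=CC[C@H](CC1=O)C(C)=C | starting material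
2 | hydrogen peroxide | OO | starting material
3 | (1R,4R,6R)-1-methyl-4-(prop-1-en-2-yl)-7-oxabicyclo[4.1.0]heptan-2-one (epoxide trans to isopropenyl) | C1[C@H](C(C)=C)C[C@H]2O[C@@]2(C)C1=O | intermediate
4 | 1-methyl-4-(prop-1-en-2-yl)-7-oxabicyclo[4.1.0]heptan-2-ol, ring stereocentres as in 3, carbinol epimers, present as its aluminium alkoxide (drawn as the alcohol) | C1[C@H](C(C)=C)C[C@H]2O[C@@]2(C)C1O | intermediate
5 | (1R,4R)-1-methyl-4-(prop-1-en-2-yl)cyclohexane-1,2-diol (tertiary hydroxyl trans to isopropenyl; C2 epimers) | OC1C[C@H](C(C)=C)CC[C@@]1(C)O | intermediate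
6 | (2R,5R)-2-hydroxy-2-methyl-5-(prop-1-en-2-yl)cyclohexan-1-one | O=C1C[C@H](C(C)=C)CC[C@@]1(C)O | intermediate
7 | triethylsilyl trifluoromethanesulfonate | CC[Si](CC)(CC)OS(=O)(=O)C(F)(F)F | starting material
8 | (2R,5R)-2-methyl-5-(prop-1-en-2-yl)-2-(triethylsilyloxy)cyclohexan-1-one | O=C1C[C@H](C(C)=C)CC[C@@]1(C)O[Si](CC)(CC)CC | intermediate
9 | 2,2,2-trifluoroethyl trifluoroacetate | FC(F)(F)COC(=O)C(F)(F)F | starting material
10 | 4-acetamidobenzenesulfonyl azide | CC(=O)Nc1ccc(cc1)S(=O)(=O)N=[N+]=[N-] | starting material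
11 | 6-methyl-3-(prop-1-en-2-yl)-2-(trifluoroacetyl)-6-(triethylsilyloxy)cyclohexan-1-one, ring stereocentres as in 8, enolised at C2 | O=C1C(C(=O)C(F)(F)F)[C@H](C(C)=C)CC[C@@]1(C)O[Si](CC)(CC)CC | intermediate
12 | (3S,6R)-2-diazo-6-methyl-3-(prop-1-en-2-yl)-6-(triethylsilyloxy)cyclohexan-1-one (silyloxy trans to isopropenyl) | [N-]=[N+]=C1[C@H](C(C)=C)CC[C@@](C)(O[Si](CC)(CC)CC)C1=O | intermediate
13 | methanol | CO | starting material
14 | [2-methyl-5-(prop-1-en-2-yl)-2-(triethylsilyloxy)cyclopentylidene]methanone (ketene), ring stereocentres as in 16 | O=C=C1[C@H](C(C)=C)CC[C@@]1(C)O[Si](CC)(CC)CC | intermediate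
15 | methyl (1R,2R,5R)-2-methyl-5-(prop-1-en-2-yl)-2-(triethylsilyloxy)cyclopentane-1-carboxylate (ester cis to isopropenyl) | COC(=O)[C@@H]1[C@H](C(C)=C)CC[C@@]1(C)O[Si](CC)(CC)CC | intermediate
16 | methyl (1S,2R,5R)-2-methyl-5-(prop-1-en-2-yl)-2-(triethylsilyloxy)cyclopentane-1-carboxylate | COC(=O)[C@H]1[C@H](C(C)=C)CC[C@@]1(C)O[Si](CC)(CC)CC | intermediate
17 | dioxygen | O=O | starting material
18 | methyl (1S,2R,5R)-5-(2-hydroxypropan-2-yl)-2-methyl-2-(triethylsilyloxy)cyclopentane-1-carboxylate | COC(=O)[C@H]1[C@H](C(C)(C)O)CC[C@@]1(C)O[Si](CC)(CC)CC | intermediate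
19 | [(1R,2R,5R)-5-(2-hydroxypropan-2-yl)-2-methyl-2-(triethylsilyloxy)cyclopentyl]methanol | OC[C@H]1[C@H](C(C)(C)O)CC[C@@]1(C)O[Si](CC)(CC)CC | intermediate
20 | (1S,2R,5R)-5-(2-hydroxypropan-2-yl)-2-methyl-2-(triethylsilyloxy)cyclopentane-1-carbaldehyde | O=C[C@H]1[C@H](C(C)(C)O)CC[C@@]1(C)O[Si](CC)(CC)CC | intermediate
21 | ethyl (2E)-4-(diethoxyphosphoryl)-3-methylbut-2-enoate (commercial E/Z mixture, drawn E) | CCOC(=O)/C=C(C)/CP(=O)(OCC)OCC | starting material
22 | ethyl (2E,4E)-5-[(1S,2R,5R)-5-(2-hydroxypropan-2-yl)-2-methyl-2-(triethylsilyloxy)cyclopentyl]-3-methylpenta-2,4-dienoate | CCOC(=O)/C=C(C)/C=C/[C@H]1[C@H](C(C)(C)O)CC[C@@]1(C)O[Si](CC)(CC)CC | intermediate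
23 | (2E,4E)-5-[(1S,2R,5R)-5-(2-hydroxypropan-2-yl)-2-methyl-2-(triethylsilyloxy)cyclopentyl]-3-methylpenta-2,4-dien-1-ol | OC/C=C(C)/C=C/[C@H]1[C@H](C(C)(C)O)CC[C@@]1(C)O[Si](CC)(CC)CC | intermediate
24 | triphenylphosphine hydrobromide | [Br-].c1ccccc1[PH+](c1ccccc1)c1ccccc1 | starting material
25 | [(2E,4E)-5-[(1S,2R,5R)-2-hydroxy-5-(2-hydroxypropan-2-yl)-2-methylcyclopentyl]-3-methylpenta-2,4-dien-1-yl]triphenylphosphonium bromide | [Br-].c1ccccc1[P+](c1ccccc1)(c1ccccc1)C/C=C(C)/C=C/[C@H]1[C@H](C(C)(C)O)CC[C@@]1(C)O | intermediate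
26 | (3E,5E)-6,10-dimethylundeca-3,5,9-trien-2-one (pseudoionone) | CC(C)=CCC/C(C)=C/C=C/C(C)=O | starting material
27 | vinylmagnesium bromide | C=C[Mg]Br | starting material
28 | (4E,6E)-3,7,11-trimethyldodeca-1,4,6,10-tetraen-3-ol (racemic) | CC(C)=CCC/C(C)=C/C=C/C(C)(O)C=C | intermediate
29 | [(2E,4E,6E)-3,7,11-trimethyldodeca-2,4,6,10-tetraen-1-yl]triphenylphosphonium bromide | [Br-].CC(C)=CCC/C(C)=C/C=C/C(C)=C/C[P+](c1ccccc1)(c1ccccc1)c1ccccc1 | intermediate
30 | (2E,4E,6E)-2,7-dimethylocta-2,4,6-trienedial | O=C/C(C)=C/C=C/C=C(C)/C=O | starting material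
31 | (2E,4E,6E,8Z,10E,12E,14E)-2,7,11,15,19-pentamethylicosa-2,4,6,8,10,12,14,18-octaenal | CC(C)=CCC/C(C)=C/C=C/C(C)=C/C=C\C(C)=C\C=C\C=C(C)\C=O | intermediate
32 | (2E,4E,6E,8E,10E,12E,14E)-2,7,11,15,19-pentamethylicosa-2,4,6,8,10,12,14,18-octaenal (C25 aldehyde) | CC(C)=CCC/C(C)=C/C=C/C(C)=C/C=C/C(C)=C/C=C/C=C(C)/C=O | intermediate
33 | (11Z)-isomer of the target, otherwise all-E, (2R,5R,6S) | CC(C)=CCC/C(C)=C/C=C/C(C)=C/C=C/C(C)=C/C=C/C=C(C)/C=C\C=C(C)\C=C\[C@H]1[C@H](C(C)(C)O)CC[C@@]1(C)O | intermediate
34 | (2R,5R,6S)-2,6-cyclolycopene-1,5-diol, all-E (CNP0169920.4) | CC(C)=CCC/C(C)=C/C=C/C(C)=C/C=C/C(C)=C/C=C/C=C(C)/C=C/C=C(C)/C=C/[C@H]1[C@H](C(C)(C)O)CC[C@@]1(C)O | target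

**Totals.** Total step count: 16. Longest linear sequence: 13 steps (steps 1–12 and 16, from (R)-carvone); steps 13–15 form the convergent C25 branch.

**Steps most likely to fail**

1. Step 6. The excited diazo ketone may lose nitrogen with a 1,2-hydrogen shift from the allylic C2–H or insert into the O–H bond of methanol instead of rearranging. The methoxide equilibration may also expel the β-silanolate. Fallback by quasi-Favorskii ring contraction, setting out from 8 and returning at 16: deprotonation of 8 with LiN(SiMe3)2 in THF at −78 °C and quenching with N-bromosuccinimide should give (2S,3S,6R)-2-bromo-6-methyl-3-(prop-1-en-2-yl)-6-(triethylsilyloxy)cyclohexan-1-one F1 (bromide expected trans to isopropenyl; its configuration is not decisive). NaOMe in MeOH then adds to the carbonyl group. Because the other α-carbon bears no hydrogen, the adduct can only collapse by a semibenzilic 1,2-shift of C5 onto the bromide-bearing carbon with loss of bromide. The same C5–C6 bond forms without a carbene, and the methoxide present equilibrates the ester to 16.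

2. Step 12. Under acid the pentadienyl cation may lose a proton or the tertiary alcohols may ionise, and silyl ether cleavage may lag behind salt formation. Fallback by reversing the polarity of the last coupling, setting out from 23 and 32 and returning at 34: MnO2 in CH2Cl2 should oxidise 23 to (2E,4E)-5-[(1S,2R,5R)-5-(2-hydroxypropan-2-yl)-2-methyl-2-(triethylsilyloxy)cyclopentyl]-3-methylpenta-2,4-dienal F2. NaBH4 in EtOH reduces 32 to (2E,4E,6E,8E,10E,12E,14E)-2,7,11,15,19-pentamethylicosa-2,4,6,8,10,12,14,18-octaen-1-ol F3. PPh3·HBr in MeOH converts this into [(2E,4E,6E,8E,10E,12E,14E)-2,7,11,15,19-pentamethylicosa-2,4,6,8,10,12,14,18-octaen-1-yl]triphenylphosphonium bromide F4, so the acid step now runs on a fragment without tertiary alcohols. Wittig coupling of F4 with F2 (NaOMe, CH2Cl2/MeOH, thermal equilibration as in step 16) gives the 5-O-triethylsilyl ether of the target carotenoid F5, and Bu4NF in THF removes the silyl group to give 34.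

3. Step 10. Addition to the hindered, α-branched aldehyde may be slow enough for base-induced enolisation, epimerisation at C6 and capture of the cis aldehyde as a lactol by the free C1 hydroxyl. Fallback by a base-free C3 plus C2 build-up, setting out from 20 and returning at 25: heating 20 with the stabilised ylide Ph3P=CHC(O)CH3 in toluene should give (3E)-4-[(1S,2R,5R)-5-(2-hydroxypropan-2-yl)-2-methyl-2-(triethylsilyloxy)cyclopentyl]but-3-en-2-one F6. Excess CH2=CHMgBr (27) in THF adds 1,2 to give (1E)-1-[(1S,2R,5R)-5-(2-hydroxypropan-2-yl)-2-methyl-2-(triethylsilyloxy)cyclopentyl]-3-methylpenta-1,4-dien-3-ol F7 (carbinol epimers). PPh3·HBr (24) in MeOH then ionises the tertiary alcohol, places phosphorus on the primary terminus with allylic transposition and removes the silyl group, giving 25.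

**Further compounds**

F1 | step 6 | (2S,3S,6R)-2-bromo-6-methyl-3-(prop-1-en-2-yl)-6-(triethylsilyloxy)cyclohexan-1-one | Br[C@H]1[C@H](C(C)=C)CC[C@@](C)(O[Si](CC)(CC)CC)C1=O
F2 | step 12 | (2E,4E)-5-[(1S,2R,5R)-5-(2-hydroxypropan-2-yl)-2-methyl-2-(triethylsilyloxy)cyclopentyl]-3-methylpenta-2,4-dienal | O=C/C=C(C)/C=C/[C@H]1[C@H](C(C)(C)O)CC[C@@]1(C)O[Si](CC)(CC)CC
F3 | step 12 | (2E,4E,6E,8E,10E,12E,14E)-2,7,11,15,19-pentamethylicosa-2,4,6,8,10,12,14,18-octaen-1-ol | CC(C)=CCC/C(C)=C/C=C/C(C)=C/C=C/C(C)=C/C=C/C=C(C)/CO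
F4 | step 12 | [(2E,4E,6E,8E,10E,12E,14E)-2,7,11,15,19-pentamethylicosa-2,4,6,8,10,12,14,18-octaen-1-yl]triphenylphosphonium bromide | [Br-].CC(C)=CCC/C(C)=C/C=C/C(C)=C/C=C/C(C)=C/C=C/C=C(C)/C[P+](c1ccccc1)(c1ccccc1)c1ccccc1
F5 | step 12 | 5-O-triethylsilyl ether of (2R,5R,6S)-2,6-cyclolycopene-1,5-diol | CC(C)=CCC/C(C)=C/C=C/C(C)=C/C=C/C(C)=C/C=C/C=C(C)/C=C/C=C(C)/C=C/[C@H]1[C@H](C(C)(C)O)CC[C@@]1(C)O[Si](CC)(CC)CC
F6 | step 10 | (3E)-4-[(1S,2R,5R)-5-(2-hydroxypropan-2-yl)-2-methyl-2-(triethylsilyloxy)cyclopentyl]but-3-en-2-one | CC(=O)/C=C/[C@H]1[C@H](C(C)(C)O)CC[C@@]1(C)O[Si](CC)(CC)CC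
F7 | step 10 | (1E)-1-[(1S,2R,5R)-5-(2-hydroxypropan-2-yl)-2-methyl-2-(triethylsilyloxy)cyclopentyl]-3-methylpenta-1,4-dien-3-ol (carbinol epimers) | C=CC(C)(O)/C=C/[C@H]1[C@H](C(C)(C)O)CC[C@@]1(C)O[Si](CC)(CC)CC
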